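The C40 skeleton is cut at the C12'–C13' σ-bond of the C11'=C12'–C13'(Me)=C14' diene. The central C13–C13' octatriene is locally C2-symmetric, so one (2E,4E,6E)-2,7-diiodoocta-2,4,6-triene linchpin is coupled in turn with two C16 dienylmetals. These differ only at C7/C8 (alkyne on ring A, ethano bridge on ring B) and both derive from one (R)-enol triflate of actinol. The key step, a stereoretentive Stille coupling of C24 polyenynyl iodide 17 (iodine on C13') with C16 dienylstannane 25 (tin on C12'), completes the conjugated heptaenyne chain with every double-bond geometry preset; desilylation then gives the target.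

Key step: step 14

Assumption: (4R,6R)-actinol (CAS 60046-49-3), the enantiopure industrial zeaxanthin building block, is taken as a commercial starting material; its C4 carbinol centre becomes C3 of ring A and C3' of ring B.

Step 1
Reactants: 1 (4R,6R)-4-hydroxy-2,2,6-trimethylcyclohexan-1-one
Product: 2 (4R,6R)-4-[(tert-butyldimethylsilyl)oxy]-2,2,6-trimethylcyclohexan-1-one
Conditions: TBSCl, imidazole, DMF, rt
Reagents that add atoms: tert-butyldimethylsilyl chloride, CC(C)(C)[Si](C)(C)Cl
Why: Imidazole-promoted silyl ether formation at the unhindered secondary alcohol protects O-3 for the enolate and organometallic steps without touching a stereocentre.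

Step 2
Reactants: 2 (4R,6R)-4-[(tert-butyldimethylsilyl)oxy]-2,2,6-trimethylcyclohexan-1-one
Product: 4 (4R)-4-[(tert-butyldimethylsilyl)oxy]-2,6,6-trimethylcyclohex-1-en-1-yl trifluoromethanesulfonate, via lithium enolate 3 (not isolated)
Conditions: LDA (LiN(iPr)2), THF, −78 to 0 °C; then PhNTf2, −78 °C to rt
Reagents that add atoms: N-phenylbis(trifluoromethanesulfonimide), O=S(=O)(N(c1ccccc1)S(=O)(=O)C(F)(F)F)C(F)(F)F
Why: Enol triflate formation is regiochemically unambiguous because only C6–H is enolisable (C2 is quaternary); the C6 stereocentre is erased on purpose and the C4 carbinol centre is retained.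

Step 3
Reactants: 4 (4R)-enol triflate; 5 (2E)-3-methylpent-2-en-4-yn-1-ol
Product: 6 (2E)-5-[(4R)-4-[(tert-butyldimethylsilyl)oxy]-2,6,6-trimethylcyclohex-1-en-1-yl]-3-methylpent-2-en-4-yn-1-ol
Conditions: Pd(PPh3)4 (cat.), CuI (cat.), Et3N, DMF, rt
Reagents that add atoms: none
Why: Sonogashira coupling of a vinyl triflate with a terminal alkyne tolerates the free allylic alcohol and the hindered 2,6,6-trimethylcyclohexenyl position, and it carries the E geometry of 5 over as C9=C10.

Step 4
Reactants: 6 ring A C15 enynol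
Product: 7 (2E)-5-[(4R)-4-[(tert-butyldimethylsilyl)oxy]-2,6,6-trimethylcyclohex-1-en-1-yl]-3-methylpent-2-en-4-ynal
Conditions: MnO2, CH2Cl2, rt
Reagents that add atoms: none
Why: Allylic oxidation with MnO2 is selective for the primary allylic alcohol and leaves the silyl ether and the enyne untouched.

Step 5
Reactants: 7 ring A C15 enynal; 8 bis(4,4,5,5-tetramethyl-1,3,2-dioxaborolan-2-yl)methane
Product: 10 ring A C16 dienylboronate, 2-[(1E,3E)-6-[(4R)-4-[(tert-butyldimethylsilyl)oxy]-2,6,6-trimethylcyclohex-1-en-1-yl]-4-methylhexa-1,3-dien-5-yn-1-yl]-4,4,5,5-tetramethyl-1,3,2-dioxaborolane, via lithiated bis(boryl)methane 9 (not isolated)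
Conditions: LiTMP (lithium 2,2,6,6-tetramethylpiperidide), THF, 0 °C; then 7, −78 °C to rt
Reagents that add atoms: none
Why: Boron–Wittig olefination, in which the lithiated geminal bis(boronate) adds 1,2 to the aldehyde and syn B–O elimination should give the (E)-alkenylboronate, makes C12 the nucleophilic terminus.

Step 6
Reactants: 11 (E)-1,2-dichloroethene; 12 propyne
Product: 13 (1E)-1-chloropent-1-en-3-yne
Conditions: 11 (5 equiv), Pd(PPh3)4 (cat.), CuI (cat.), piperidine, THF, rt, sealed vessel; product carried on as a THF solution after removal of excess 11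
Reagents that add atoms: none
Why: Sonogashira coupling of a vinyl chloride proceeds with retention of the E geometry, and the large excess of the volatile dichloride should hold the reaction at the stage of one C–Cl bond.

Step 7
Reactants: 13 (1E)-1-chloropent-1-en-3-yne; 12 propyne
Product: 14 (4E)-oct-4-ene-2,6-diyne
Conditions: PdCl2(PhCN)2 (cat.), CuI (cat.), piperidine, THF, rt, sealed vessel
Reagents that add atoms: none
Why: A second Sonogashira coupling, at the C–Cl bond that the conjugated alkynyl group activates towards oxidative addition, proceeds with retention, so the E geometry of 11 becomes the C15=C15' double bond.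

Step 8
Reactants: 14 (4E)-oct-4-ene-2,6-diyne
Product: 16 (2E,4E,6E)-2,7-diiodoocta-2,4,6-triene, via bis(alkenylzirconocene) 15 (not isolated)
Conditions: Cp2Zr(H)Cl (2.5 equiv), THF, rt to 40 °C; then I2, THF, −78 to 0 °C, dark
Reagents that add atoms: iodine, II
Why: Hydrozirconation is a syn addition that, after equilibration with a slight excess of Cp2Zr(H)Cl, should place zirconium on the less hindered methyl-bearing alkyne carbon remote from the alkene, and iodinolysis with retention then gives the E-configured C13 and C13' iodides.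

Step 9
Reactants: 10 ring A C16 dienylboronate; 16 (2E,4E,6E)-2,7-diiodoocta-2,4,6-triene
Product: 17 C24 iodide, tert-butyl{[(1R)-4-[(3E,5E,7E,9E,11E)-12-iodo-3,7-dimethyltrideca-3,5,7,9,11-pentaen-1-yn-1-yl]-3,5,5-trimethylcyclohex-3-en-1-yl]oxy}dimethylsilane
Conditions: 16 (3 equiv), Pd(OAc)2 (cat.), SPhos, aq. K3PO4, THF, rt, dark
Reagents that add atoms: none
Why: Suzuki–Miyaura coupling forms C12–C13 with retention at both partners, and the excess of the C2-symmetric diiodide (recoverable) biases the reaction toward monocoupling.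

Step 10
Reactants: 18 (4-bromobut-1-yn-1-yl)trimethylsilane; 4 (4R)-enol triflate
Product: 20 tert-butyl{[(1R)-3,5,5-trimethyl-4-[4-(trimethylsilyl)but-3-yn-1-yl]cyclohex-3-en-1-yl]oxy}dimethylsilane, via alkylzinc bromide 19 (not isolated)
Conditions: Zn dust, LiCl, THF, 50 °C; then 4, Pd(dppf)Cl2 (cat.), THF/NMP, 60 °C
Reagents that add atoms: none
Why: Zinc insertion into the primary bromide followed by Negishi coupling with the enol triflate forges the sp2–sp3 C6'–C7' bond of the saturated bridge, with the dppf ligand disfavouring β-hydride elimination and the ring stereocentre remote from the reaction.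

Step 11
Reactants: 20 ring B silylalkyne
Product: 21 {[(1R)-4-(but-3-yn-1-yl)-3,5,5-trimethylcyclohex-3-en-1-yl]oxy}(tert-butyl)dimethylsilane
Conditions: K2CO3, MeOH, rt
Reagents that add atoms: none
Why: Base-mediated protodesilylation of the alkynylsilane in methanol frees the terminal alkyne while the secondary silyl ether survives.

Step 12
Reactants: 21 ring B terminal alkyne
Product: 23 tert-butyl{[(1R)-4-[(3E)-4-iodo-3-methylbut-3-en-1-yl]-3,5,5-trimethylcyclohex-3-en-1-yl]oxy}dimethylsilane, via alkenyldimethylalane 22 (not isolated)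
Conditions: Me3Al, Cp2ZrCl2 (cat.), CH2Cl2, 0 °C to rt; then I2, THF, −30 to 0 °C
Reagents that add atoms: trimethylaluminium, C[Al](C)C; iodine, II
Why: Zirconium-catalysed methylalumination (carboalumination) of the terminal alkyne is a syn addition that delivers methyl to the internal carbon, and iodinolysis with retention should give the (E)-trisubstituted vinyl iodide that defines C9'=C10'.

Step 13
Reactants: 23 ring B (E)-vinyl iodide; 24 (E)-1,2-bis(tributylstannyl)ethene
Product: 25 ring B C16 dienylstannane, tributyl[(1E,3E)-6-[(4R)-4-[(tert-butyldimethylsilyl)oxy]-2,6,6-trimethylcyclohex-1-en-1-yl]-4-methylhexa-1,3-dien-1-yl]stannane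
Conditions: 24 (3 equiv), PdCl2(MeCN)2 (cat.), DMF, rt, dark
Reagents that add atoms: none
Why: Stille coupling with retention forms C10'–C11', and the excess of the distannane confines the reaction to one tin terminus so that the (1E,3E)-dienylstannane results.

Step 14
Reactants: 17 C24 iodide; 25 ring B C16 dienylstannane
Product: 26 bis(tert-butyldimethylsilyl) ether of (3R,3'R)-7,8-didehydro-7',8'-dihydro-β,β-carotene-3,3'-diol
Conditions: Pd2(dba)3 (cat.), AsPh3, NMP, rt to 40 °C, dark, argon
Reagents that add atoms: none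
Why: Stille coupling, in which zerovalent palladium inserts into the C13'–I bond of 17, the dienyl group of 25 passes from tin to palladium and reductive elimination forms the C12'–C13' σ-bond. The closest known reaction type is the alkenyl iodide–alkenylstannane coupling used to assemble polyenes and carotenoids. No ring is closed and no stereocentre is created; the step instead needs complete retention of the E geometry at C13'=C14' and C11'=C12', which the stereospecific oxidative addition, transmetalation and reductive elimination sequence provides. The weakly donating AsPh3 ligand accelerates transmetalation so that the coupling should run near room temperature in the dark, which limits E/Z isomerisation of the polyene. Chemoselectivity is secured because each partner carries a single reactive terminus, while the hindered C7≡C8 alkyne and both silyl ethers are inert.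

Step 15
Reactants: 26 bis-silyl ether
Product: 27 (3R,3'R)-7,8-didehydro-7',8'-dihydro-β,β-carotene-3,3'-diol (all-E)
Conditions: Bu4NF, THF, 0 °C to rt, dark
Reagents that add atoms: none
Why: Fluoride-mediated cleavage of both silyl ethers under non-acidic conditions that the polyenyne tolerates leaves both carbinol centres untouched and should give the (3R,3'R)-diol.

Compound list
1 | (4R,6R)-4-hydroxy-2,2,6-trimethylcyclohexan-1-one ((4R,6R)-actinol) | O=C1C(C)(C)C[C@H](O)C[C@H]1C | starting material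
2 | (4R,6R)-4-[(tert-butyldimethylsilyl)oxy]-2,2,6-trimethylcyclohexan-1-one | O=C1C(C)(C)C[C@H](O[Si](C)(C)C(C)(C)C)C[C@H]1C | intermediate
3 | lithium (4R)-4-[(tert-butyldimethylsilyl)oxy]-2,6,6-trimethylcyclohex-1-en-1-olate | CC1=C(O[Li])C(C)(C)C[C@H](O[Si](C)(C)C(C)(C)C)C1 | intermediate
4 | (4R)-4-[(tert-butyldimethylsilyl)oxy]-2,6,6-trimethylcyclohex-1-en-1-yl trifluoromethanesulfonate | CC1=C(OS(=O)(=O)C(F)(F)F)C(C)(C)C[C@H](O[Si](C)(C)C(C)(C)C)C1 | intermediate
5 | (2E)-3-methylpent-2-en-4-yn-1-ol | C#C/C(C)=C/CO | starting material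
6 | (2E)-5-[(4R)-4-[(tert-butyldimethylsilyl)oxy]-2,6,6-trimethylcyclohex-1-en-1-yl]-3-methylpent-2-en-4-yn-1-ol | CC1=C(C#C/C(C)=C/CO)C(C)(C)C[C@H](O[Si](C)(C)C(C)(C)C)C1 | intermediate
7 | (2E)-5-[(4R)-4-[(tert-butyldimethylsilyl)oxy]-2,6,6-trimethylcyclohex-1-en-1-yl]-3-methylpent-2-en-4-ynal | CC1=C(C#C/C(C)=C/C=O)C(C)(C)C[C@H](O[Si](C)(C)C(C)(C)C)C1 | intermediate
8 | bis(4,4,5,5-tetramethyl-1,3,2-dioxaborolan-2-yl)methane | C(B1OC(C)(C)C(C)(C)O1)B1OC(C)(C)C(C)(C)O1 | starting material
9 | lithio-bis(4,4,5,5-tetramethyl-1,3,2-dioxaborolan-2-yl)methane | [Li]C(B1OC(C)(C)C(C)(C)O1)B1OC(C)(C)C(C)(C)O1 | intermediate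
10 | ring A C16 dienylboronate, 2-[(1E,3E)-6-[(4R)-4-[(tert-butyldimethylsilyl)oxy]-2,6,6-trimethylcyclohex-1-en-1-yl]-4-methylhexa-1,3-dien-5-yn-1-yl]-4,4,5,5-tetramethyl-1,3,2-dioxaborolane | CC1=C(C#C/C(C)=C/C=C/B2OC(C)(C)C(C)(C)O2)C(C)(C)C[C@H](O[Si](C)(C)C(C)(C)C)C1 | intermediate
11 | (E)-1,2-dichloroethene | Cl/C=C/Cl | starting material
12 | propyne | CC#C | starting material
13 | (1E)-1-chloropent-1-en-3-yne | CC#C/C=C/Cl | intermediate
14 | (4E)-oct-4-ene-2,6-diyne | CC#C/C=C/C#CC | intermediate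
15 | (2E,4E,6E)-octa-2,4,6-triene-2,7-diylbis[chlorobis(cyclopentadienyl)zirconium] | C/C(=C\C=C\C=C(/C)[Zr](Cl)(C1C=CC=C1)C1C=CC=C1)[Zr](Cl)(C1C=CC=C1)C1C=CC=C1 | intermediate
16 | (2E,4E,6E)-2,7-diiodoocta-2,4,6-triene | C/C(I)=C\C=C\C=C(/C)I | intermediate
17 | C24 iodide, tert-butyl{[(1R)-4-[(3E,5E,7E,9E,11E)-12-iodo-3,7-dimethyltrideca-3,5,7,9,11-pentaen-1-yn-1-yl]-3,5,5-trimethylcyclohex-3-en-1-yl]oxy}dimethylsilane | CC1=C(C#C/C(C)=C/C=C/C(C)=C/C=C/C=C(\C)I)C(C)(C)C[C@H](O[Si](C)(C)C(C)(C)C)C1 | intermediate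
18 | (4-bromobut-1-yn-1-yl)trimethylsilane | C[Si](C)(C)C#CCCBr | starting material
19 | [4-(trimethylsilyl)but-3-yn-1-yl]zinc bromide | C[Si](C)(C)C#CCC[Zn]Br | intermediate
20 | tert-butyl{[(1R)-3,5,5-trimethyl-4-[4-(trimethylsilyl)but-3-yn-1-yl]cyclohex-3-en-1-yl]oxy}dimethylsilane | C[Si](C)(C)C#CCCC1=C(C)C[C@@H](O[Si](C)(C)C(C)(C)C)CC1(C)C | intermediate
21 | {[(1R)-4-(but-3-yn-1-yl)-3,5,5-trimethylcyclohex-3-en-1-yl]oxy}(tert-butyl)dimethylsilane | C#CCCC1=C(C)C[C@@H](O[Si](C)(C)C(C)(C)C)CC1(C)C | intermediate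
22 | [(1E)-4-[(4R)-4-[(tert-butyldimethylsilyl)oxy]-2,6,6-trimethylcyclohex-1-en-1-yl]-2-methylbut-1-en-1-yl]dimethylalane | C/C(=C\[Al](C)C)CCC1=C(C)C[C@@H](O[Si](C)(C)C(C)(C)C)CC1(C)C | intermediate
23 | tert-butyl{[(1R)-4-[(3E)-4-iodo-3-methylbut-3-en-1-yl]-3,5,5-trimethylcyclohex-3-en-1-yl]oxy}dimethylsilane | C/C(=C\I)CCC1=C(C)C[C@@H](O[Si](C)(C)C(C)(C)C)CC1(C)C | intermediate
24 | (E)-1,2-bis(tributylstannyl)ethene | CCCC[Sn](CCCC)(CCCC)/C=C/[Sn](CCCC)(CCCC)CCCC | starting material
25 | ring B C16 dienylstannane, tributyl[(1E,3E)-6-[(4R)-4-[(tert-butyldimethylsilyl)oxy]-2,6,6-trimethylcyclohex-1-en-1-yl]-4-methylhexa-1,3-dien-1-yl]stannane | CCCC[Sn](CCCC)(CCCC)/C=C/C=C(\C)CCC1=C(C)C[C@@H](O[Si](C)(C)C(C)(C)C)CC1(C)C | intermediate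
26 | bis(tert-butyldimethylsilyl) ether of (3R,3'R)-7,8-didehydro-7',8'-dihydro-β,β-carotene-3,3'-diol (all-E) | CC1=C(C#C/C(C)=C/C=C/C(C)=C/C=C/C=C(C)/C=C/C=C(\C)CCC2=C(C)C[C@@H](O[Si](C)(C)C(C)(C)C)CC2(C)C)C(C)(C)C[C@H](O[Si](C)(C)C(C)(C)C)C1 | intermediate
27 | (3R,3'R)-7,8-didehydro-7',8'-dihydro-β,β-carotene-3,3'-diol (all-E) | CC1=C(C#C/C(C)=C/C=C/C(C)=C/C=C/C=C(C)/C=C/C=C(\C)CCC2=C(C)C[C@@H](O)CC2(C)C)C(C)(C)C[C@H](O)C1 | target

Total step count: 15.
Longest linear sequence: 8 steps (steps 1, 2, 10, 11, 12, 13, 14, 15; the ring A branch through steps 1, 2, 3, 4, 5, 9, 14, 15 is equally long).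

Steps most likely to fail

Step 14. Slow transmetalation may allow geometric isomerisation of the polyene at palladium, homocoupling of the stannane, or protodestannylation of 25 during handling. The fallback is a hydrozirconation–Negishi coupling that generates the C12' nucleophile from an alkyne in the coupling flask and still forms the C12'–C13' bond. It sets out from 23 and 17. Sonogashira coupling of 23 with ethynyltrimethylsilane (Pd(PPh3)4, CuI, Et3N) would give the silyl enyne F1. K2CO3 in MeOH would then give the terminal enyne F2. Syn-hydrozirconation with Cp2Zr(H)Cl would give the (1E,3E)-dienylzirconocene chloride F3, and transmetalation with ZnCl2 the dienylzinc chloride F4. Pd(PPh3)4-catalysed coupling of F4 with 17 should come back to the route at 26.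

Step 9. Coupling at both C–I termini of 16 (statistical over-reaction to the symmetric bis-adduct) and protodeboronation of 10 may erode the monocoupling. The fallback desymmetrises the C8 unit before it meets the ring A half. It sets out from 14 and 10. Hydrozirconation of an excess of 14 with one equivalent of Cp2Zr(H)Cl would give the mono-zirconocene F5, and iodinolysis the iododienyne F6. Suzuki–Miyaura coupling of F6 with 10 (Pd(OAc)2, SPhos, aq. K3PO4) would give the propynyl-terminated C24 trienediyne F7. Hydrozirconation of its unhindered propynyl terminus would give the alkenylzirconocene F8; the C7≡C8 alkyne, flanked by ring A and C9, should be too hindered to react. Iodinolysis of F8 comes back to the route at 17.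

Step 10. Oxidative addition at the hindered tetrasubstituted triflate may be slower than β-hydride elimination or reduction at the alkylpalladium stage, or than decay of the zinc reagent. The fallback builds the C7'–C8' bond by sp3–sp3 alkylation instead of cross-coupling. It sets out from 4. Pd(OAc)2/dppp-catalysed methoxycarbonylation (CO, MeOH, Et3N, DMF) would give the ester F9. Reduction with (iBu)2AlH would give the allylic alcohol F10, and CBr4/PPh3 the allylic bromide F11. SN2 alkylation of F11 with 3-(trimethylsilyl)propargyllithium F12 (from 1-(trimethylsilyl)propyne and n-BuLi, THF, −78 °C) comes back to the route at 20.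

Further compounds
F1 | step 14 | tert-butyl{[(1R)-3,5,5-trimethyl-4-[(3E)-3-methyl-6-(trimethylsilyl)hex-3-en-5-yn-1-yl]cyclohex-3-en-1-yl]oxy}dimethylsilane | C[Si](C)(C)C#C/C=C(\C)CCC1=C(C)C[C@@H](O[Si](C)(C)C(C)(C)C)CC1(C)C
F2 | step 14 | tert-butyl{[(1R)-3,5,5-trimethyl-4-[(3E)-3-methylhex-3-en-5-yn-1-yl]cyclohex-3-en-1-yl]oxy}dimethylsilane | C#C/C=C(\C)CCC1=C(C)C[C@@H](O[Si](C)(C)C(C)(C)C)CC1(C)C
F3 | step 14 | chlorobis(cyclopentadienyl)[(1E,3E)-6-[(4R)-4-[(tert-butyldimethylsilyl)oxy]-2,6,6-trimethylcyclohex-1-en-1-yl]-4-methylhexa-1,3-dien-1-yl]zirconium | Cl[Zr](/C=C/C=C(\C)CCC1=C(C)C[C@@H](O[Si](C)(C)C(C)(C)C)CC1(C)C)(C1C=CC=C1)C1C=CC=C1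
F4 | step 14 | [(1E,3E)-6-[(4R)-4-[(tert-butyldimethylsilyl)oxy]-2,6,6-trimethylcyclohex-1-en-1-yl]-4-methylhexa-1,3-dien-1-yl]zinc chloride | Cl[Zn]/C=C/C=C(\C)CCC1=C(C)C[C@@H](O[Si](C)(C)C(C)(C)C)CC1(C)C
F5 | step 9 | chlorobis(cyclopentadienyl)[(2E,4E)-octa-2,4-dien-6-yn-2-yl]zirconium | C/C(=C\C=C\C#CC)[Zr](Cl)(C1C=CC=C1)C1C=CC=C1
F6 | step 9 | (2E,4E)-2-iodoocta-2,4-dien-6-yne | C/C(I)=C\C=C\C#CC
F7 | step 9 | tert-butyl{[(1R)-4-[(3E,5E,7E,9E)-3,7-dimethyltrideca-3,5,7,9-tetraene-1,11-diyn-1-yl]-3,5,5-trimethylcyclohex-3-en-1-yl]oxy}dimethylsilane | CC1=C(C#C/C(C)=C/C=C/C(C)=C/C=C/C#CC)C(C)(C)C[C@H](O[Si](C)(C)C(C)(C)C)C1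
F8 | step 9 | chlorobis(cyclopentadienyl)zirconium derivative of F7 with zirconium on C13' (12-zirconio-3,7-dimethyltrideca-3,5,7,9,11-pentaen-1-ynyl chain, all-E) | CC1=C(C#C/C(C)=C/C=C/C(C)=C/C=C/C=C(\C)[Zr](Cl)(C2C=CC=C2)C2C=CC=C2)C(C)(C)C[C@H](O[Si](C)(C)C(C)(C)C)C1
F9 | step 10 | methyl (4R)-4-[(tert-butyldimethylsilyl)oxy]-2,6,6-trimethylcyclohex-1-ene-1-carboxylate | COC(=O)C1=C(C)C[C@@H](O[Si](C)(C)C(C)(C)C)CC1(C)C
F10 | step 10 | [(4R)-4-[(tert-butyldimethylsilyl)oxy]-2,6,6-trimethylcyclohex-1-en-1-yl]methanol | OCC1=C(C)C[C@@H](O[Si](C)(C)C(C)(C)C)CC1(C)C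
F11 | step 10 | {[(1R)-4-(bromomethyl)-3,5,5-trimethylcyclohex-3-en-1-yl]oxy}(tert-butyl)dimethylsilane | BrCC1=C(C)C[C@@H](O[Si](C)(C)C(C)(C)C)CC1(C)C
F12 | step 10 | 3-(trimethylsilyl)prop-2-yn-1-yllithium | [Li]CC#C[Si](C)(C)C
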